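(The numbers are assumed; the run is a simulation.)

Precatalyst and catalyst together hold the charge at every moment, so one share gives the other.

    coupling partner + catalyst + left-handed substrate → catalyst + left-handed product (k1 = 68300 M⁻² s⁻¹)
    coupling partner + catalyst + right-handed substrate → catalyst + right-handed product (k2 = 34300 M⁻² s⁻¹)
    gas ⇌ coupling partner, rate k3*(csat - [coupling partner]) (k3 = 0.126 s⁻¹, csat = 17 mM)
    precatalyst → catalyst (k4 = 0.00650 s⁻¹)

left-handed substrate 0.050 M; gas 17 mM (held); precatalyst 95 µM; right-handed substrate 0.050 M

- the form that holds most of the catalyst when 5.0% of the left-handed substrate and right-handed substrate together are converted (catalyst / precatalyst)
- its share of the catalyst then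
- factor on the rate of making left-handed product when 5.0% of the left-handed substrate and right-handed substrate together are converted if precatalyst is charged twice over
- factor on the rate when 5.0% of the left-handed substrate and right-handed substrate together are converted if precatalyst is charged at 500 µM instead

- catalyst is single-handed; left-handed substrate and right-handed substrate are mirror images of each other, charged as a racemate, each of them at the stated concentration
- at the start none of coupling partner is dissolved
- charge of left-handed substrate (flask): 0.050 M

Decide whether the next run should be charged with 500 µM of precatalyst instead of 95 µM. Start with the small thing, the catalyst. In this flask, the point of 5.0% conversion falls at 17.5 s, and step 4 runs by itself, so reckon: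

catalyst fraction = 1 − exp(−0.00650 s⁻¹ × 17.5 s) = 10.8%

Call this the activated share: the fraction of the precatalyst charge that has become catalyst by a given time. Precatalyst therefore keeps 89.2% of the charge.

Because the activation time 154 s is longer than 17.5 s, the activated share stays close to its straight-line value:

0.00650 s⁻¹ × 17.5 s = 11.4%

So, up to that time, the catalyst grows close to in proportion to both charge and time. Now hold the coupling partner level equal between flasks, and treat the substrates as barely changed. The rate then climbs straight from zero, and the fixed conversion is the area of a triangle under it, so rate times time stays the same. Since the rate also goes as charge times time, it goes as the square root of the charge: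

doubled charge: 1.41
charge of 500 µM: 2.29

By this reckoning, charging 5.26 times the precatalyst gives a factor of 2.29, which is less than proportional. Keep the present charge unless that factor is worth the cost.

The forecast names precatalyst at 89%, with factors of 1.33 and 1.9, lower than my roots. Its ground is that “the dissolved partner is drawn down as catalyst builds”.

The simulation gives precatalyst at 89.2%, with factors of 1.34 and 1.92, lower than my roots and close to the forecast. In this flask, catalyst holds 10.8% of the charge at that conversion. The flask charged at 500 µM holds 94.1% as precatalyst at the same conversion, an activated share of 5.90%. Reckoned with the first flask's activated share of 10.8%, it therefore contains 2.88 times the catalyst of the first flask at that conversion, while its rate there stands 1.92 times as high.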